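**Plan**

1. The target is 2-hydroxy-3-icosyl-5-methoxy-1,4-benzoquinone (ring C1–C6: C1=O, C2–OH, C3–icosyl, C4=O, C5–OMe, C6–H). The retrosynthesis first undoes the redox/O-benzyl adjustment (back to the 2-O-benzyl hydroquinone). It then cuts ring bond C1–C2 by retro-6π-electrocyclisation to a dienylketene, which folds back to a 4-hydroxycyclobutenone, and last cuts C3–C4 (vinyllithium + ketone).
2. Enabling feature: the four-carbon arc C1(=O)–C6H=C5(OMe)–C4(=O), with its para oxygens and the methoxy group, is a squaric acid skeleton, and a cyclobutenone is a masked vinylketene. C2(O)=C3(icosyl) is the enol ether of docosanal.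
3. Forward: dimethyl squarate → methyl semisquarate; docosanal → benzyl enol ether → β-bromo enol ether; Br/Li exchange and 1,2-addition join chain and four-membered ring (C3–C4). Thermolysis then builds the only ring of the target, the six-membered carbocycle, by 4π-opening/6π-closure (C1–C2), and hydrogenolysis/air oxidation ends at the quinone.
4. Stereochemistry: the target has none. The carbinol centre of the cyclobutenone and the sp3 centre of the dienone intermediate are racemic and are erased in the key step.

Key step: step 5

Remark: the target has no stereocentre and no stereogenic double bond, so the given structure is one achiral compound and no enantiomer has to be selected; docosanal is taken as a catalogue aldehyde.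

**Route**

Step 1
Reactants: 1 dimethyl squarate (3,4-dimethoxycyclobut-3-ene-1,2-dione)
Product: 3 3-methoxycyclobut-3-ene-1,2-dione, via hydroxycyclobutenone 2 (not isolated)
Conditions: LiAlH(Ot-Bu)3 (1.05 equiv), THF, −78 °C; 1 M HCl quench; then conc. HCl (cat.), CH2Cl2, rt
Reagents that add atoms: water, O (supplies the oxygen of the new C=O)
Why: The hindered hydride should reduce one of the two equivalent vinylogous-ester carbonyls once (1,2-reduction), and acid then ionises the carbinol and hydrolyses the methoxy-stabilised allyl cation with loss of methanol (allylic transposition/vinylogous ester hydrolysis), the standard entry to semisquaric esters.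

Step 2
Reactants: 4 docosanal
Product: 6 1-(benzyloxy)docos-1-ene (E/Z mixture), via dibenzyl acetal 5 (not isolated)
Conditions: BnOTMS (2.2 equiv), TMSOTf (5 mol %), CH2Cl2, −78 °C; then i-Pr2NEt (1.5 equiv), TMSOTf (1.2 equiv), −20 °C → rt
Reagents that add atoms: benzyloxytrimethylsilane, C[Si](C)(C)OCc1ccccc1
Why: Noyori acetalisation followed in the same flask by Gassman elimination of the acetal (TMSOTf/Hünig base) should give the benzyl enol ether, whose E/Z composition is irrelevant because both isomers give the same dibromide-derived product in step 3.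

Step 3
Reactants: 6 1-(benzyloxy)docos-1-ene
Product: 8 (Z)-2-bromo-1-(benzyloxy)docos-1-ene, via dibromo ether 7 (not isolated)
Conditions: Br2 (1.0 equiv), CH2Cl2, −78 °C; then Et3N (3 equiv), −78 °C → rt; stored over K2CO3
Reagents that add atoms: bromine, BrBr
Why: Bromine adds to the enol ether and the α-bromide of the resulting α,β-dibromo ether ionises to an oxocarbenium ion from which base removes the C2 proton (bromination–dehydrobromination, as for 5-bromo-3,4-dihydro-2H-pyran), the Z isomer (Br cis to OBn, chain trans to oxygen) being expected to predominate.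

Step 4
Reactants: 8 (Z)-2-bromo-1-(benzyloxy)docos-1-ene; 3 3-methoxycyclobut-3-ene-1,2-dione
Product: 10 4-[(1Z)-1-(benzyloxy)docos-1-en-2-yl]-4-hydroxy-3-methoxycyclobut-2-en-1-one (racemic), via vinyllithium 9 (not isolated)
Conditions: t-BuLi (2.0 equiv), Et2O, −78 °C; then cannulated into 3, THF, −78 °C; H2O quench at −78 °C; Et3N-deactivated silica
Reagents that add atoms: none
Why: Bromine–lithium exchange proceeds with retention to the O-chelated cis-β-alkoxyvinyllithium (stable at −78 °C like (Z)-2-ethoxyvinyllithium), which should add 1,2 to the more electrophilic carbonyl of 3 (the one next to the methoxy-bearing carbon, not part of the vinylogous ester), as organolithiums do with 3-alkoxycyclobutenediones; the new carbinol centre is racemic and is destroyed in step 5.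

Step 5
Reactants: 10 4-[(1Z)-1-(benzyloxy)docos-1-en-2-yl]-4-hydroxy-3-methoxycyclobut-2-en-1-one
Product: 13 2-(benzyloxy)-3-icosyl-5-methoxybenzene-1,4-diol, via dienylketene 11 (not isolated), via cyclohexadienone 12 (not isolated)
Conditions: PhMe (degassed, dilute), 110 °C, Ar; product kept under Ar and used directly
Reagents that add atoms: none
Why: Heating should trigger the thermally allowed conrotatory 4π-electrocyclic opening of the cyclobutenone (cleavage of the C(=O)–C(OH) σ-bond), the donor hydroxyl rotating outward so that the alkenyl group turns inward and the s-cis dienylketene 11 results. A disrotatory 6π-electrocyclisation then joins the ketene carbon to the benzyloxy-bearing vinyl terminus, which closes the six-membered carbocycle (6π-electrocyclic closure; the new ring bond lies between the future C1 carbonyl carbon and the oxygen-bearing C2) and gives cyclohexa-2,4-dienone 12, whose enolisation to the aromatic hydroquinone 13 makes the cascade irreversible. The closest known reaction type is the Moore–Liebeskind ring expansion of 4-alkenyl- and 4-aryl-4-hydroxycyclobutenones to hydroquinones and quinones. No stereocentre is created for the target: the carbinol centre of 10 becomes sp2 on ring opening and the sp3 centre of 12 is erased on aromatisation, so the configuration of 10 and the geometry of its enol ether leave no trace in 13. The step needs torquoselectivity (OH outward), which the strong donor character of hydroxyl secures and which also keeps the OH away from the ketene (no butenolide), and it needs regiocontrol of five different ring substituents, which is fixed by connectivity because the ketene carbon and the carbinol carbon must become the para C1 and C4 oxygens with H, OMe, icosyl and OBn locked between them.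

Step 6
Reactants: 13 2-(benzyloxy)-3-icosyl-5-methoxybenzene-1,4-diol
Product: 15 Irisoquin-D (2-hydroxy-3-icosyl-5-methoxycyclohexa-2,5-diene-1,4-dione), via benzenetriol 14 (not isolated)
Conditions: H2 (1 atm), 10% Pd/C, EtOAc, rt; filtration (Celite); then air, rt
Reagents that add atoms: none
Why: Hydrogenolysis of the aryl benzyl ether over Pd/C unveils the 1,2,4-benzenetriol 14 while holding the ring at the hydroquinone level, and such hydroxyhydroquinones should be oxidised by air to the 2-hydroxy-1,4-benzoquinone tautomer, the methyl ether being untouched.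

**Compound list**

1 | dimethyl squarate (3,4-dimethoxycyclobut-3-ene-1,2-dione) | COC1=C(OC)C(=O)C1=O | starting material
2 | 4-hydroxy-2,3-dimethoxycyclobut-2-en-1-one (racemic) | COC1=C(OC)C(=O)C1O | intermediate (not isolated)
3 | 3-methoxycyclobut-3-ene-1,2-dione (methyl semisquarate) | COC1=CC(=O)C1=O | intermediate
4 | docosanal | CCCCCCCCCCCCCCCCCCCCCC=O | starting material
5 | 1,1-bis(benzyloxy)docosane (docosanal dibenzyl acetal) | CCCCCCCCCCCCCCCCCCCCCC(OCc1ccccc1)OCc1ccccc1 | intermediate (not isolated)
6 | 1-(benzyloxy)docos-1-ene (E/Z mixture) | CCCCCCCCCCCCCCCCCCCCC=COCc1ccccc1 | intermediate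
7 | benzyl 1,2-dibromodocosyl ether (diastereomer mixture) | CCCCCCCCCCCCCCCCCCCCC(Br)C(Br)OCc1ccccc1 | intermediate (not isolated)
8 | (Z)-2-bromo-1-(benzyloxy)docos-1-ene (Br cis to OBn) | CCCCCCCCCCCCCCCCCCCC/C(Br)=C/OCc1ccccc1 | intermediate
9 | [1-(benzyloxy)docos-1-en-2-yl]lithium (Li cis to OBn) | CCCCCCCCCCCCCCCCCCCC/C([Li])=C/OCc1ccccc1 | intermediate (not isolated)
10 | 4-[(1Z)-1-(benzyloxy)docos-1-en-2-yl]-4-hydroxy-3-methoxycyclobut-2-en-1-one (racemic) | CCCCCCCCCCCCCCCCCCCC/C(=C/OCc1ccccc1)C2(O)C(OC)=CC2=O | intermediate
11 | 6-(benzyloxy)-4-hydroxy-5-icosyl-3-methoxyhexa-1,3,5-trien-1-one (dienylketene; OH outward, OBn cis to C4) | CCCCCCCCCCCCCCCCCCCC/C(=C/OCc1ccccc1)/C(O)=C(/OC)C=C=O | intermediate (not isolated)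
12 | 6-(benzyloxy)-4-hydroxy-5-icosyl-3-methoxycyclohexa-2,4-dien-1-one (racemic) | O=C1C=C(OC)C(O)=C(CCCCCCCCCCCCCCCCCCCC)C1OCc2ccccc2 | intermediate (not isolated)
13 | 2-(benzyloxy)-3-icosyl-5-methoxybenzene-1,4-diol | COc1cc(O)c(OCc2ccccc2)c(CCCCCCCCCCCCCCCCCCCC)c1O | intermediate
14 | 3-icosyl-5-methoxybenzene-1,2,4-triol | COc1cc(O)c(O)c(CCCCCCCCCCCCCCCCCCCC)c1O | intermediate (not isolated)
15 | Irisoquin-D (2-hydroxy-3-icosyl-5-methoxycyclohexa-2,5-diene-1,4-dione; achiral) | CCCCCCCCCCCCCCCCCCCCC1=C(O)C(=O)C=C(OC)C1=O | target

**Count**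

Total steps: 6. Longest linear sequence: 5 steps (steps 2–6 from docosanal); step 1 is a one-step side branch that joins at step 4.

**Steps most likely to fail, with fallbacks**

Step 4. The lithiated enol ether may lose lithium benzyloxide by β-elimination before it adds (especially material derived from any E-bromide), and the semisquarate may suffer proton transfer at its vinylic C–H instead of carbonyl addition. The fallback sets out from 3 and returns at 15; it uses a vinyllithium without a β-leaving group and installs the C2 oxygen afterwards. Nonadecylmagnesium bromide and 2,3-dibromopropene (CuI cat., THF) give 2-bromodocos-1-ene F1. Exchange with t-BuLi gives (docos-1-en-2-yl)lithium F2, which adds to 3 to give 4-(docos-1-en-2-yl)-4-hydroxy-3-methoxycyclobut-2-en-1-one F3. The same thermal 4π/6π ring expansion (PhMe, 110 °C) gives 2-icosyl-6-methoxybenzene-1,4-diol F4, which is oxidised (air or Ag2O) to 2-icosyl-6-methoxycyclohexa-2,5-diene-1,4-dione F5. Nucleophilic epoxidation (H2O2, Na2CO3) of the alkyl-substituted enone double bond gives 1-icosyl-3-methoxy-7-oxabicyclo[4.1.0]hept-3-ene-2,5-dione F6. The known acid-mediated isomerisation of a quinone epoxide to a hydroxyquinone (silica-supported H2SO4) then delivers 15.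

Step 5. The free tertiary hydroxyl may intercept the ketene (lactonisation) if the inward-pointing benzyloxy group slows the 6π closure, or the allylic carbinol may ionise with help from the enol ether before ring opening. The fallback sets out from 10 and returns at 13; it masks the hydroxyl so that the ketene can only recyclise or undergo the 6π closure. Silylation of 10 (TMSCl, Et3N, DMAP, CH2Cl2) gives 4-[(1Z)-1-(benzyloxy)docos-1-en-2-yl]-3-methoxy-4-(trimethylsilyloxy)cyclobut-2-en-1-one F9. Thermolysis (PhMe, 110 °C) of this silyl ether, a known variant of the ring expansion, gives 2-(benzyloxy)-3-icosyl-5-methoxy-4-(trimethylsilyloxy)phenol F10, and K2CO3/MeOH removes the silyl group to give 13.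

Step 3. The α-bromo benzyl ether may fragment (bromide attack at the benzylic carbon) before elimination, and control of the double-bond geometry may be poor. The fallback sets out from 4 and returns at 8; it never forms the dibromo ether. α-Bromination of 4 (Br2·dioxane, CH2Cl2, 0 °C) gives 2-bromodocosanal F7. Noyori acetalisation (BnOTMS, cat. TMSOTf, −78 °C) gives 1,1-bis(benzyloxy)-2-bromodocosane F8, and Gassman elimination (TMSOTf, i-Pr2NEt, CH2Cl2) gives 8.

**Further compounds**

F1 | step 4 | 2-bromodocos-1-ene | CCCCCCCCCCCCCCCCCCCCC(Br)=C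
F2 | step 4 | (docos-1-en-2-yl)lithium | CCCCCCCCCCCCCCCCCCCCC([Li])=C
F3 | step 4 | 4-(docos-1-en-2-yl)-4-hydroxy-3-methoxycyclobut-2-en-1-one (racemic) | CCCCCCCCCCCCCCCCCCCCC(=C)C1(O)C(OC)=CC1=O
F4 | step 4 | 2-icosyl-6-methoxybenzene-1,4-diol | COc1cc(O)cc(CCCCCCCCCCCCCCCCCCCC)c1O
F5 | step 4 | 2-icosyl-6-methoxycyclohexa-2,5-diene-1,4-dione | COC1=CC(=O)C=C(CCCCCCCCCCCCCCCCCCCC)C1=O
F6 | step 4 | 1-icosyl-3-methoxy-7-oxabicyclo[4.1.0]hept-3-ene-2,5-dione (racemic) | COC1=CC(=O)C2OC2(CCCCCCCCCCCCCCCCCCCC)C1=O
F7 | step 3 | 2-bromodocosanal (racemic) | CCCCCCCCCCCCCCCCCCCCC(Br)C=O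
F8 | step 3 | 1,1-bis(benzyloxy)-2-bromodocosane (racemic) | CCCCCCCCCCCCCCCCCCCCC(Br)C(OCc1ccccc1)OCc1ccccc1
F9 | step 5 | 4-[(1Z)-1-(benzyloxy)docos-1-en-2-yl]-3-methoxy-4-(trimethylsilyloxy)cyclobut-2-en-1-one (racemic) | CCCCCCCCCCCCCCCCCCCC/C(=C/OCc1ccccc1)C2(O[Si](C)(C)C)C(OC)=CC2=O
F10 | step 5 | 2-(benzyloxy)-3-icosyl-5-methoxy-4-(trimethylsilyloxy)phenol | COc1cc(O)c(OCc2ccccc2)c(CCCCCCCCCCCCCCCCCCCC)c1O[Si](C)(C)C
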